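The earlier runs and the new flask are simulated for substances that don't exist, noise included.

A small charge of second substrate matters to the rate if it spends coupling partner, so we reckon with the partner left and not with the target made.

in all of them: starting material 0.21 M; free catalyst 1 mol%

| charge | second substrate | coupling partner | remark |
|---|---|---|---|
| north-west | 0.50 equiv | 1 equiv | run made earlier |
| west | 0.50 equiv | 4 equiv | run made earlier |
| flask | 0.500 equiv | 2.00 equiv |  |

| run | time / min | target / % | starting material / % |
|---|---|---|---|
| north-west | 12.0 | 4 | 103 |
| north-west | 25.0 | 2 | 97 |
| north-west | 40.0 | 0 | 99 |
| north-west | 50.0 | 4 | 95 |
| north-west | 60.0 | 0 | 97 |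
| north-west | 80.0 | 1 | 97 |
| west | 12.0 | 1 | 98 |
| west | 25.0 | 4 | 95 |
| west | 40.0 | 8 | 93 |
| west | 50.0 | 12 | 87 |
| west | 60.0 | 13 | 88 |
| west | 80.0 | 20 | 82 |

(standard deviation of a reading: 2 percentage points)

- what was read earlier has a scatter of 2 percentage points, one standard deviation
- no earlier run changes the charge of second substrate; that part of a forecast is a guess

1. apparent order in second substrate when 50% of the starting material are converted (percent change of the rate of making target for one percent more second substrate charged)
2. apparent order in coupling partner when 50% of the starting material are converted (percent change of the rate of making target for one percent more coupling partner charged)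

The west run makes 20% of target in 80.0 min, while the north-west run shows no rise beyond the scatter of 2 percentage points. Our own supposition is that the rate is first order in partner, and that each starting material and each second substrate takes one partner. With the second substrate taken off, the two runs hold partner in the ratio 7.00, not 4.00. The north-west run should then stand at 2.86% after 80.0 min; it reads 1%, which is within the scatter.

We therefore carry one quantity, the partner left: the charge of coupling partner, less what the conversion has taken, less the charge of second substrate, supposed used up by then. At the conversion asked about, this flask has 1.00 equiv of partner left, which is half of its charge, so on our supposition the partner's factor in the rate stands at that fraction of what the charge gives. One percent more of a charge changes the partner left by a percentage equal to that charge over the partner left. Our reckoning gives an order of 2.00 in coupling partner and −0.500 in second substrate.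

The forecast takes 2 for coupling partner (range 1.3 to 3) and 1 for second substrate (range 0 to 2.5), with the words “First order is a plausible guess”. On second substrate its sign differs from ours.

The flask gives −0.53 in second substrate and 2.1 in coupling partner.

    starting material + free catalyst ⇌ catalyst intermediate A (K = 62.0 L mol⁻¹, k = 0.270 L mol⁻¹ s⁻¹)
    coupling partner + catalyst intermediate A → free catalyst + target (k = 0.0140 L mol⁻¹ s⁻¹)
    second substrate + free catalyst ⇌ catalyst intermediate B (K = 300 L mol⁻¹, k = 5.00 L mol⁻¹ s⁻¹)
    coupling partner + catalyst intermediate B → free catalyst + second product (k = 0.0260 L mol⁻¹ s⁻¹)
    catalyst intermediate A → spent catalyst (k = 1.30 × 10⁻⁵ s⁻¹)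

At 2.00 h this flask has 19.4% of its second substrate left, against 87.3% of its starting material. Carried on to 20.0 h, where starting material stands at 5.01% and second substrate at 0%, the partner left comes to 27.5% of the charge, and this flask holds 27.8% of its coupling partner.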